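Retrosynthesis: the carbon skeleton is cut once, at C12–C13 of the octacosanoyl chain (C1 = ester carbonyl), into two carboxylic acids that are joined by a mixed Kolbe electrolysis, an anodic decarboxylative radical–radical coupling of two carbons of like polarity. Behind that, the free carboxyl of the C1–C12 half is traced to the C13=C14 alkene of erucic acid, and the ester C–O bond to 2-phenylethanol.
Enabling feature: C12 and C13 are plain CH2 groups of an unbranched (CH2)26 chain with no heteroatom or branch at or next to either, so each can be generated as a primary alkyl radical from a CO2H one carbon further out. The ester C1(=O)–O lies ten CH2 groups from the radical carbon, and the only ring, the phenyl ring, lies beyond the ester.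
Forward: erucic acid 1 and 2-phenylethanol 2 give ester 3; oxidative cleavage of C13=C14 gives, via aldehyde 4, the half-ester 5, whose two carboxyl ends are differentiated from the start; cross-Kolbe coupling of 5 with heptadecanoic acid 6 joins the C12 and C16 halves to give target 7. No ring is formed.
Stereochemistry: the target has no stereocentre and no stereogenic double bond, so it is achiral and nothing has to be controlled; the Z alkene of 1 is consumed in step 2.

Key step: step 3

Step 1
Reactants: 1 erucic acid ((Z)-docos-13-enoic acid); 2 2-phenylethanol
Product: 3 2-phenylethyl (Z)-docos-13-enoate
Conditions: DCC (1.1 equiv), DMAP (0.1 equiv), CH2Cl2, 0 °C to rt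
Reagents that add atoms: none
Why: Steglich esterification (carbodiimide activation, DMAP-catalysed acyl transfer to the primary alcohol) runs under neutral conditions at room temperature, so the C13=C14 alkene should not migrate along the chain, and esterifying C1 before the alkene is cleaved is what differentiates the two later carboxyl groups.

Step 2
Reactants: 3 2-phenylethyl (Z)-docos-13-enoate
Product: 5 13-oxo-13-(2-phenylethoxy)tridecanoic acid, via 2-phenylethyl 13-oxotridecanoate 4 (not isolated)
Conditions: OsO4 (1 mol %), Oxone (4 equiv KHSO5), DMF, rt; Na2SO3 quench
Reagents that add atoms: potassium peroxymonosulfate (active component of Oxone), [K+].[O-]S(=O)(=O)OO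
Why: Osmium-catalysed oxidative cleavage with peroxymonosulfate (osmylation of the only C=C, oxidative fragmentation of the osmate ester at the aldehyde level, then oxidation of the aldehyde to the acid by peroxymonosulfate in DMF) should turn C13 into the free carboxyl while the phenyl ring and the ester stay untouched, and the co-formed nonanoic acid is volatile enough to be removed by bulb-to-bulb distillation before 5 is crystallised.

Step 3
Reactants: 5 13-oxo-13-(2-phenylethoxy)tridecanoic acid; 6 heptadecanoic acid
Product: 7 2-phenylethyl octacosanoate
Conditions: 5 (1 equiv), 6 (4 equiv), KOH (5 mol % of total CO2H), MeOH, undivided cell, smooth Pt anode/Pt cathode, constant current ca. 0.25 A cm⁻², 45–50 °C, stopped while still faintly acidic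
Reagents that add atoms: none
Why: At the platinum anode the carboxylates of 5 and 6 (about 5 % neutralisation) are each oxidised by one electron to acyloxy radicals, which lose CO2 in the anode layer to give the primary 12-oxo-12-(2-phenylethoxy)dodecyl and hexadecyl radicals; these arise side by side at high local concentration and combine, which forms the C12–C13 bond of the octacosanoyl chain, while protons are reduced to H2 at the cathode. The closest known reaction type is the mixed (crossed) Kolbe electrolysis of a fatty acid with an alkanedioic acid half-ester, the classical anodic chain extension. No ring is closed and no stereocentre is formed, so there is no mode of closure or facial control to specify. The step needs cross-coupling over homo-coupling, which is statistical and is secured for the valuable partner by the four-fold excess of 6; the two symmetrical homodimers (a C32 alkane and a C24 diester) differ enough in polarity from 7 to be removed by chromatography and crystallisation, and unreacted 6 is recovered by base extraction. It also needs the one-electron radical path over the two-electron Hofer–Moest path, which the substrates secure because both radicals are unbranched primary alkyl radicals with no heteroatom or branch at the α- or β-carbon, helped by smooth platinum, high current density and a weakly acidic medium. The ester carbonyl is ten CH2 groups from the radical centre and the phenyl ring is an unactivated monoalkylbenzene that should be harder to oxidise than the adsorbed carboxylate layer, and because the bulk stays acidic to the end, methoxide formed at the cathode should be quenched before it can transesterify the 2-phenylethyl ester.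

Compound list
1 | erucic acid ((Z)-docos-13-enoic acid) | CCCCCCCC/C=C\CCCCCCCCCCCC(=O)O | starting material
2 | 2-phenylethanol | OCCc1ccccc1 | starting material
3 | 2-phenylethyl (Z)-docos-13-enoate | CCCCCCCC/C=C\CCCCCCCCCCCC(=O)OCCc1ccccc1 | intermediate
4 | 2-phenylethyl 13-oxotridecanoate | O=CCCCCCCCCCCCC(=O)OCCc1ccccc1 | intermediate (not isolated)
5 | 13-oxo-13-(2-phenylethoxy)tridecanoic acid | OC(=O)CCCCCCCCCCCC(=O)OCCc1ccccc1 | intermediate
6 | heptadecanoic acid | CCCCCCCCCCCCCCCCC(=O)O | starting material
7 | 2-phenylethyl octacosanoate (phenylethyl n-octacosanoate) | CCCCCCCCCCCCCCCCCCCCCCCCCCCC(=O)OCCc1ccccc1 | target

Total step count: 3. Longest linear sequence: 3 steps (1 → 3 → 5 → 7); 6 enters in the last step as a purchased partner.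

Steps most likely to fail

Step 3. Statistical pairing of the two radicals diverts material into homocoupling, the waxy products may coat the anode and push the potential into the two-electron regime, and the ester may exchange with methanol if the electrolyte drifts alkaline. The fallback is a polar copper-catalysed alkyl–alkyl coupling that makes the same C12–C13 bond and sets out from 2. Fischer esterification of 2 with commercial 12-bromododecanoic acid (cat. TsOH, toluene, Dean–Stark) gives 2-phenylethyl 12-bromododecanoate F1. 1-Bromohexadecane and magnesium in THF give hexadecylmagnesium bromide F2. Slow addition of F2 to F1 with Li2CuCl4 (3 mol %) and NMP in THF at 0 °C should displace the primary bromide faster than the Grignard reagent attacks the ester, and the route is rejoined at 7.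

Step 2. Cleavage of a greasy substrate that dissolves poorly in DMF may stop short at the aldehyde level, and C9 acid carried over into the electrolysis would enter the radical pool. The fallback abandons the alkene cleavage and sets out from 2, which is heated with a three-fold excess of commercial tridecanedioic acid and cat. TsOH in toluene (Dean–Stark). The excess diacid makes mono-esterification the statistically favoured outcome, unreacted diacid crystallises on cooling and is recycled, and chromatography should give 5 directly, where the route is rejoined (no compound outside the list: F0).

Step 1. The activated acid may undergo 1,3-acyl migration to an unreactive N-acylurea, and the urea may be hard to remove completely from a greasy, non-crystalline ester. The fallback sets out from 1: oxalyl chloride and cat. DMF in CH2Cl2 give (Z)-docos-13-enoyl chloride F3, which with 2 and pyridine in CH2Cl2 at 0 °C should give 3, where the route is rejoined.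

Further compounds
F1 | step 3 | 2-phenylethyl 12-bromododecanoate | BrCCCCCCCCCCCC(=O)OCCc1ccccc1
F2 | step 3 | hexadecylmagnesium bromide | CCCCCCCCCCCCCCCC[Mg]Br
F0 | step 2 | none | none
F3 | step 1 | (Z)-docos-13-enoyl chloride | CCCCCCCC/C=C\CCCCCCCCCCCC(=O)Cl
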